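The decision is to stop reading these runs in percent of the E charged and to read them as the concentration of D delivered into the flask, percent times charge.

| flask | E | remark | time |
|---|---|---|---|
| Wednesday's | 0.25 mM | run made earlier |  |
| Sunday's | 1 mM | run made earlier |  |
| flask | 0.50 mM |  | 2.0 min |

| run | time / s | D / % | L / % |
|---|---|---|---|
| Wednesday's | 10.0 | 0.9 | 0 |
| Wednesday's | 20.0 | 2.8 | 0 |
| Wednesday's | 50.0 | 6.6 | 0.1 |
| Wednesday's | 120 | 9.4 | 0 |
| Sunday's | 30.0 | 1.6 | 0 |
| Sunday's | 60.0 | 1.5 | 0.6 |
| Sunday's | 90.0 | 1.8 | 0 |
| Sunday's | 120 | 3.9 | 0 |

(standard deviation of a reading: 0.5 percentage points)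

- what is said of D includes L
- L, E is a solid; its amount is given per volume of the solution
- the numbers in the tables scatter with a standard deviation of 0.5 percentage points
- steps under discussion: J <-> D; D <-> G; E <-> J; G <-> J; L <-> D
- at the start none of E is in solution

1. amount of D and L together at 2.0 min, in percent of the E charged
2. concentration of D in solution at 2.0 min, in percent of saturation

Read across the tables, Wednesday's 6.6% at 50.0 s becomes 0.0165 mM, and Sunday's 1.5% at 60.0 s becomes 0.0150 mM. Sunday's charge was 4.00 times as large, yet a Sunday reading carries a scatter of 0.00500 mM, so these two readings, taken at neighbouring times, agree within that scatter. Read so, they look like zero order in the charge of E.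

The last rows part: Wednesday's reaches 0.0235 mM and has flattened, while Sunday's reaches 0.0390 mM. The flask's charge lies between the two, and this reckoning, as its own choice, commits to Sunday's row, whose last step shows no slowing. The delivered [D] at 2.0 min, percent times charge, is carried over unchanged, which gives the flask 7.80%. That figure rests on one reading, whose scatter comes to 1 percentage point on the flask's charge.

L stays near zero, at most 0.6% against a scatter of 0.5 points, so the readings bound the saturation of D from below and give no figure for it.

The forecast says 5.5% and 50%, holding that “supply is limited by something like dissolved-substrate saturation”. Its yield lies below this reckoning.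

The flask gives 7.31% and 12.6%.

    J ⇌ D (K = 29.0, k = 0.470 s⁻¹)
    D ⇌ G (K = 10.0, k = 0.0970 s⁻¹)
    E ⇌ J, rate k3*(cs3 - [J]) while solid is left; crystals form when [J] > cs3 (solubility = 0.310 mM, k = 0.0100 s⁻¹)
    G ⇌ J (k = 0.00590 s⁻¹)
    L ⇌ D, rate k5*(cs5 - [D]) while solid is left; crystals form when [D] > cs5 (solubility = 0.290 mM, k = 3.20 s⁻¹)

The flask's delivered [D] is 0.0365 mM against the carried 0.0390 mM, so the reckoned yield stands 0.49 points high. The forecast's yield is within its margin, and its saturation stands 37 points high. At 2.00 min the flask still holds 26.1% as E. The neighbouring flask, charged with 1.2 mM of E, gets the same reckoning: 0.0390 mM over that charge is 3.25%. It keeps 69% of its charge and gives 3.04%, a delivered [D] of 0.0365 mM.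

(All runs stem from a simulated flask for an exercise; scatter was added.)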